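## The problem

Compound 22 is a ten-membered lactone. C1 to C9 and the ring oxygen make up the ring, O9–C1 is the ester bond, C5=C6 is an E alkene and C9 carries a propyl group (C10–C12). C7 and C8 carry free hydroxyls, and the C2 oxygen is acylated by (2E,4E)-muconic acid, whose far carboxyl is free.

A ring of this size is costly to close. An E alkene inside it is not safely the thermodynamic isomer, so the geometry is better fixed in an open chain than made in a reversible ring closure.

C7 (R), C8 (S) and C9 (R) are contiguous and have the 7,8-threo, 8,9-erythro pattern of C2–C4 of D-arabinose, so they can be taken from the chiral pool. C2 (R) is insulated from them by the ester on one side and by C3–C6 on the other. None of the three can be expected to control it, so it must be set by a reagent or corrected by a stereospecific substitution.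

The muconic half-ester is a doubly activated diene with a free acid. Once acylated, C2–H is alpha to the lactone carbonyl and epimerisable. C7–O is allylic. The side chain therefore goes on last, and the closing steps avoid base and nucleophiles.

The enabling feature is that C2 is oxygenated, C3 and C4 are unsubstituted methylenes and C5 is an alkenyl carbon. C1–C4 can thus be drawn as 1-hydroxycyclopropane-1-carboxylic acid with an extra C2–C4 bond. Opening that bond turns C2 into a carbonyl and C4 into a nucleophile aimed at C5.

## Retrosynthesis

**Side chain and protecting groups.** Target 22 is traced to its fully protected form 21, and 21 is cut at the C2–O acyl bond into alcohol 18 and the half-ester 20. This keeps the Michael-acceptor diene out of every earlier step. The 4-methoxybenzyl ester in 20 is chosen because one acid treatment removes it together with the 7,8-acetonide. The forward reaction has to acylate a secondary alpha-hydroxy lactone without epimerising C2.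

**C2 stereocentre.** Alcohol 18 is traced to the 2-oxo lactone 17 by removing the C2–H bond. An alpha-keto ester is the most electrophilic carbonyl in the molecule and a classical substrate for chiral boranes. No other group needs protection, and either C2 epimer remains usable because the acylation can run with retention or inversion.

**Ring (key cut).** Keto lactone 17 is cut at C4–C5 and C2–C4 is reconnected, which gives the open-chain cyclopropanol ester 16 with an E-alkenyl iodide. The neighbouring cuts are weaker:
- Closing at O9–C1 would need an activated acyl group next to an oxygenated, epimerisable C2.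
- Closing at C5=C6 by metathesis would make the alkene geometry in the ring-forming event.
- The C4–C5 cut puts the ester bond in place by a simple intermolecular acylation, keeps the alkene geometry from an acyclic olefination, and lets the strain of the cyclopropane drive the ring closure.

The forward step must make the palladium homoenolate couple, not eliminate, and cyclise, not oligomerise.

**Alkenyl iodide and cyclopropanol.** Cyclopropanol 16 comes from its silyl ether 15, so the tertiary hydroxyl is masked during the earlier steps. Iodide 15 is cut at C5=C6 into aldehyde 13 and iodoform 14 (Takai olefination), which sets the E geometry under non-basic conditions. Aldehyde 13 comes from dithioacetal 12, which keeps C6 masked until the ester is in place.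

**Ester bond.** Dithioacetal ester 12 is cut at O9–C1 into alcohol 7 and the silylated acid 10, joined through mixed anhydride 11. Acid 10 comes from commercial 1-hydroxycyclopropane-1-carboxylic acid 8 by way of the bis-silylated acid 9. Esterifying before the aldehyde is released keeps the C9 hydroxyl from forming a lactol with C6.

**Sugar segment.** Alcohol 7 is cut at C10–C11. An ethyl nucleophile opens the terminal epoxide 6. Epoxide 6 comes from diol 4 through the primary tosylate 5. Diol 4 comes from diacetonide 3 by loss of the terminal acetonide. Diacetonide 3 comes from D-arabinose diethyl dithioacetal 2, and 2 from D-arabinose 1. All three ring stereocentres C7–C9 are bought; only one C–C bond is made in this segment.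

**Half-ester.** Half-ester 20 is made by monoalkylation of (2E,4E)-muconic acid 19, so the diene geometry is purchased.

## Roads not taken

**Alternative 1: Passerini union of C1, C2 and the muconate.**
- Cut: C1–C2 and the C2–O acyl bond together.
- Forward key step: aldehyde A2 (C2 as the formyl carbon, with the E alkene, the acetonide and a C9 silyl ether), an aryl isocyanide supplying C1 and a muconic half-ester combine under a chiral phosphoric acid to give the alpha-acyloxy anilide A1. The ring would be closed later by converting the anilide into an acyl donor and lactonising onto O9.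
- Merits: it is convergent and sets C2 while attaching the side chain, which saves a separate reduction and acylation. Its ring closure, a macrolactonisation, is a precedented reaction type for lactones of this size. In these two respects it is better than the chosen plan.
- Weak points: catalytic enantioselective Passerini reactions are selective only for a narrow range of partners, and an unbranched aliphatic aldehyde with a conjugated dienoic acid is not a favourable pair. The remote centres of A2 give no help. The lactonisation must activate a carboxyl whose alpha carbon already bears the muconate, so C2 epimerisation and acyl migration threaten at the most valuable stage. The diene ester must also survive anilide activation and ring closure.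
- Comparison: the chosen plan closes the ring by an irreversible C–C bond formation that does not touch C2, and it introduces the muconate only after the ring exists.

**Alternative 2: cyclobutene anhydride as a latent muconic half-acid.**
- Cut: the two C=C bonds of the side chain only; the ring synthesis is left open.
- Forward key step: alcohol 18 opens the meso anhydride A5 to the cis-cyclobutene half-ester A4. Heating with catalytic iodine then opens the four-membered ring and equilibrates the diene, giving the acetonide A3 of the target.
- Merits: the anhydride can acylate only once and releases the free acid in the same step. No statistical half-ester preparation and no carboxyl protecting group are needed. On atom and step economy of the side chain it is better than step 13 plus the ester cleavage of the chosen plan.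
- Weak points: A5 is not a shelf reagent. The thermal conrotatory opening of a cis-disubstituted cyclobutene gives the E,Z diene first. The iodine equilibration that corrects it acts through reversible iodine-atom addition, which can also reach the ring alkene C5=C6, whose E geometry may not be the thermodynamic one. The free acid and the alpha-acyloxy lactone are heated together.
- Comparison: the chosen plan buys the E,E geometry with cheap muconic acid and never exposes the ring alkene to heat or iodine radicals. This road could be grafted onto the chosen ring synthesis if step 13 proved wasteful.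

**Alternative 3: tin-directed fragmentation of a bicyclic hemiketal.**
- Cut (in reverse): C1 is reconnected to C6 to give the fused cyclohexane–tetrahydropyran hemiketal A7 with a stannyl group on C5.
- Forward key step: Pb(OAc)4 oxidises A7, cleaves C1–C6 and forms the lactone carbonyl and the C5=C6 alkene, giving lactone A6.
- Merits: the ten-membered ring arises by a unimolecular fragmentation, with no dilution and no entropic penalty. The alkene geometry follows stereospecifically from the anti-periplanar C–Sn and C1–C6 bonds. C2 is already in place. The reaction type is known for medium-ring lactones, so this key step stands on firmer ground than that of the chosen plan.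
- Weak points: A7 needs three extra stereocentres (C1, C5, C6) set in a defined relation and then destroyed. C7–C9 sit in a pyran and C2 in a carbocycle, so the sugar pattern cannot be bought as directly. Tin and lead are used stoichiometrically. A6 carries the same silyl group on O2 and O7, which must be told apart before the muconate can be attached.
- Comparison: the chosen plan offers a short chiral-pool route to all three ring centres, no sacrificial stereocentres and a differentiated C2 oxygen. It pays for these with an untested ring closure.

Key step: step 11

## Route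

Numbering: C1 is the lactone carbonyl and C12 the methyl end of the propyl group. In the carbohydrate names of 2–7, 12 and 13, sugar C1–C5 correspond to C6–C10. The descriptor of C8 is R in the acetonides and S in the free diol, with no change in geometry.

Assumption: in step 12 the alkoxycarbonyl flank of the 2-oxo lactone is taken to act as the smaller, activating substituent toward Ipc2BCl, as the usual model for alpha-keto esters would have it; the first run settles which enantiomer of the borane leads to 18.

Step 1
Reactants: 1 D-arabinose
Product: 2 D-arabinose diethyl dithioacetal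
Conditions: EtSH, conc. HCl, 0 °C
Reagents that add atoms: ethanethiol, CCS
Why: Fischer dithioacetal formation traps the open-chain aldehyde; no stereocentre is touched.

Step 2
Reactants: 2 D-arabinose diethyl dithioacetal
Product: 3 2,3:4,5-di-O-isopropylidene-D-arabinose diethyl dithioacetal
Conditions: 2,2-dimethoxypropane, acetone, TsOH·H2O (cat.), rt
Reagents that add atoms: 2,2-dimethoxypropane, COC(C)(C)OC (acetone, CC(C)=O, as co-solvent supplies the same isopropylidene unit)
Why: Thermodynamic acetonation takes the terminal diol and the threo 2,3-diol (trans-dioxolane) in preference to the erythro 3,4-pair.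

Step 3
Reactants: 3 2,3:4,5-di-O-isopropylidene-D-arabinose diethyl dithioacetal
Product: 4 2,3-O-isopropylidene-D-arabinose diethyl dithioacetal (free 4,5-diol)
Conditions: AcOH/H2O (7:3), 40 °C, run to partial conversion, 3 recycled
Reagents that add atoms: none
Why: Selective acetal hydrolysis; the terminal monosubstituted dioxolane hydrolyses faster than the internal trans-disubstituted one, and the dithioacetal is inert to aqueous acid.

Step 4
Reactants: 4 2,3-O-isopropylidene-D-arabinose diethyl dithioacetal
Product: 6 4,5-anhydro-2,3-O-isopropylidene-D-arabinose diethyl dithioacetal, via primary tosylate 5 (not isolated)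
Conditions: NaH (2.2 equiv), 1-(p-toluenesulfonyl)imidazole (1.05 equiv), THF, 0 °C → rt
Reagents that add atoms: none
Why: One-flask conversion of a terminal 1,2-diol to the epoxide: the primary alkoxide is sulfonylated first and the secondary alkoxide then displaces the tosylate (intramolecular Williamson closure), so the configuration of the future C9 is retained.

Step 5
Reactants: 6 4,5-anhydro-2,3-O-isopropylidene-D-arabinose diethyl dithioacetal
Product: 7 5,6,7-trideoxy-2,3-O-isopropylidene-D-arabino-heptose diethyl dithioacetal (free C9 hydroxyl, propyl group complete)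
Conditions: EtMgBr (3 equiv), CuI (20 mol%), THF, −40 → 0 °C; aq. NH4Cl
Reagents that add atoms: ethylmagnesium bromide, CC[Mg]Br
Why: Copper-catalysed Grignard opening of a terminal epoxide occurs at the unsubstituted carbon (SN2), making C10–C11 without touching the C–O bond at the stereocentre; dithioacetal and acetonide are inert.

Step 6
Reactants: 8 1-hydroxycyclopropane-1-carboxylic acid
Product: 10 1-[(tert-butyldimethylsilyl)oxy]cyclopropane-1-carboxylic acid, via bis-silylated acid 9 (not isolated)
Conditions: TBSOTf (2.3 equiv), 2,6-lutidine, CH2Cl2, 0 °C; then K2CO3, MeOH/H2O, rt; aq. KHSO4 to pH 4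
Reagents that add atoms: tert-butyldimethylsilyl trifluoromethanesulfonate, CC(C)(C)[Si](C)(C)OS(=O)(=O)C(F)(F)F
Why: Exhaustive silylation followed by selective methanolysis of the labile silyl ester is the standard way to O-silyl alpha-hydroxy acids; the silyl ether survives mild carbonate.

Step 7
Reactants: 7 5,6,7-trideoxy-2,3-O-isopropylidene-D-arabino-heptose diethyl dithioacetal; 10 1-[(tert-butyldimethylsilyl)oxy]cyclopropane-1-carboxylic acid
Product: 12 4-O-{1-[(tert-butyldimethylsilyl)oxy]cyclopropane-1-carbonyl}-5,6,7-trideoxy-2,3-O-isopropylidene-D-arabino-heptose diethyl dithioacetal, via mixed anhydride 11 (not isolated)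
Conditions: 10, 2,4,6-Cl3C6H2COCl, Et3N, THF, rt; then 7, DMAP, toluene, rt → 40 °C
Reagents that add atoms: none
Why: Yamaguchi esterification copes with a hindered secondary alcohol and an alpha-quaternary acid; the acid has no alpha-hydrogen, so neither ketene formation nor epimerisation can occur, and the O9–C1 bond is made intermolecularly.

Step 8
Reactants: 12 dithioacetal ester
Product: 13 4-O-{1-[(tert-butyldimethylsilyl)oxy]cyclopropane-1-carbonyl}-5,6,7-trideoxy-2,3-O-isopropylidene-aldehydo-D-arabino-heptose (C6 aldehyde)
Conditions: I2, NaHCO3, acetone/H2O, 0 °C; crude aldehyde used at once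
Reagents that add atoms: water, O
Why: Iodine-mediated oxidative hydrolysis of a dithioacetal under bicarbonate buffer is neutral enough for the silyl ether, the ester, the acetonide and the alpha-alkoxy aldehyde.

Step 9
Reactants: 13 aldehyde; 14 iodoform
Product: 15 (1R)-1-[(4R,5R)-5-[(E)-2-iodoethenyl]-2,2-dimethyl-1,3-dioxolan-4-yl]butyl 1-[(tert-butyldimethylsilyl)oxy]cyclopropane-1-carboxylate
Conditions: CrCl2 (8 equiv), CHI3 (3 equiv), THF/1,4-dioxane (1:6), 0 °C → rt, dark
Reagents that add atoms: none
Why: Takai iodo-olefination; the geminal dichromium reagent adds to the aldehyde and anti elimination gives the E alkenyl iodide, and the medium is non-basic, so the alpha-alkoxy centre C7 should not epimerise.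

Step 10
Reactants: 15 silyl-protected alkenyl iodide
Product: 16 (1R)-1-[(4R,5R)-5-[(E)-2-iodoethenyl]-2,2-dimethyl-1,3-dioxolan-4-yl]butyl 1-hydroxycyclopropane-1-carboxylate
Conditions: HF·pyridine, pyridine, THF, 0 °C → rt
Reagents that add atoms: none
Why: Buffered acidic fluoride cleaves the silyl ether without generating a free alkoxide, which avoids base-induced opening of the cyclopropanol; acetonide, ester and alkenyl iodide tolerate it.

Step 11
Reactants: 16 cyclopropanol alkenyl iodide
Product: 17 (5E,7R,8R,9R)-7,8-(isopropylidenedioxy)-2-oxododec-5-en-9-olide (ten-membered 2-oxo lactone)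
Conditions: Pd(OAc)2 (20 mol%), 2-dicyclohexylphosphino-2′,4′,6′-triisopropylbiphenyl (40 mol%), Cs2CO3 (2 equiv), degassed toluene, 80 °C; catalyst pre-stirred, 16 added over 12 h by syringe pump to a final 1 mM
Reagents that add atoms: none
Why: Proposed new method: zerovalent palladium, generated from Pd(OAc)2 and the biaryl phosphine, should insert into the C5–I bond of 16 with retention of the E geometry, the carbonate should exchange iodide for the tertiary cyclopropanolate, and strain-driven beta-carbon elimination should open the three-membered ring to a palladium homoenolate bound at C4, with C2 becoming the ketone. Reductive elimination between C4 (sp3) and C5 (sp2) then forms the ring bond; the closest known reaction type is the intermolecular palladium-catalysed ring-opening cross-coupling of cyclopropanols with aryl and alkenyl halides to beta-substituted ketones, and neither a ring-closing version nor a cyclopropanol with an ester on the carbinol carbon has been demonstrated. The ten-membered ring closes in the endo sense, by contraction of an eleven-membered palladacycle (Pd, C5–C9, O, C1–C4) at the reductive elimination, so the new bond and the alkene both lie in the ring. No stereocentre is created: the cyclopropane is symmetric, so cleavage of either ring bond gives the same C2 ketone, C7–C9 are spectators, and the alkene geometry is inherited from 15. Two selectivities are required: reductive elimination must outrun beta-hydride elimination from C3 of the homoenolate, which the bulky, electron-rich ligand is chosen to secure, and ring closure must outrun intermolecular coupling, which slow addition into a dilute, catalyst-rich solution is meant to secure. The substrate helps in that the trans-dioxolane freezes the C7–C8 rotor and the ester prefers its Z conformation, and in that release of the cyclopropane strain (about 27 kcal/mol) makes the C–C cleavage irreversible and pays for the strain of the medium ring.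

Step 12
Reactants: 17 2-oxo lactone
Product: 18 (2R,5E,7R,8R,9R)-2-hydroxy-7,8-(isopropylidenedioxy)dodec-5-en-9-olide
Conditions: Ipc2BCl (2 equiv, its enantiomer chosen for the 2R alcohol), THF, −78 → −30 °C; then CH3CHO, 0 °C → rt; aq. NaHCO3
Reagents that add atoms: none
Why: Asymmetric reduction of an alpha-keto ester with B-chlorodiisopinocampheylborane; hydride is passed from an isopinocampheyl group in a boat-like six-membered transition state with the lactone carboxyl toward the pinanyl methyl and the C3–C4 chain away from it, which with the chosen enantiomer should deliver the 2R alcohol under reagent control, and the lactone, the alkene and the acetonide are not reduced.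

Step 13
Reactants: 19 (2E,4E)-muconic acid
Product: 20 (2E,4E)-6-[(4-methoxybenzyl)oxy]-6-oxohexa-2,4-dienoic acid (mono-4-methoxybenzyl muconate)
Conditions: 19 (3 equiv), 4-methoxybenzyl chloride (1 equiv), KHCO3 (1.1 equiv), DMF, 50 °C
Reagents that add atoms: 4-methoxybenzyl chloride, COc1ccc(CCl)cc1
Why: Carboxylate O-alkylation under statistical control; the excess of cheap diacid and one equivalent of base favour the monoester, which is separated from the neutral diester and the sparingly soluble diacid by extraction.

Step 14
Reactants: 18 2R-hydroxy lactone; 20 mono-4-methoxybenzyl muconate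
Product: 21 (2R,5E,7R,8R,9R)-7,8-(isopropylidenedioxy)-2-{[(2E,4E)-6-[(4-methoxybenzyl)oxy]-6-oxohexa-2,4-dienoyl]oxy}dodec-5-en-9-olide
Conditions: EDC·HCl, DMAP (cat.), CH2Cl2, 0 °C → rt
Reagents that add atoms: none
Why: Steglich esterification acylates the alcohol oxygen with retention at C2; catalytic DMAP at low temperature limits epimerisation of the alpha-acyloxy lactone and conjugate addition to the diene.

Step 15
Reactants: 21 protected target
Product: 22 (2R,5E,7R,8S,9R)-2-{[(2E,4E)-5-carboxypenta-2,4-dienoyl]oxy}-7,8-dihydroxydodec-5-en-9-olide (CNP0476488.6)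
Conditions: CF3CO2H/CH2Cl2/H2O (5:5:1), anisole, 0 °C → rt
Reagents that add atoms: none
Why: One acid treatment hydrolyses the acetonide and ionises the 4-methoxybenzyl ester (the cation is trapped by anisole); no base or nucleophile meets the muconate or the C2 centre, and all four stereocentres are untouched.

## Compound list

1 | D-arabinose (open-chain form) | O=C[C@@H](O)[C@H](O)[C@H](O)CO | starting material
2 | D-arabinose diethyl dithioacetal | CCSC(SCC)[C@@H](O)[C@H](O)[C@H](O)CO | intermediate
3 | 2,3:4,5-di-O-isopropylidene-D-arabinose diethyl dithioacetal | CCSC(SCC)[C@H]1OC(C)(C)O[C@@H]1[C@H]2COC(C)(C)O2 | intermediate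
4 | 2,3-O-isopropylidene-D-arabinose diethyl dithioacetal | CCSC(SCC)[C@H]1OC(C)(C)O[C@@H]1[C@H](O)CO | intermediate
5 | 2,3-O-isopropylidene-5-O-(p-toluenesulfonyl)-D-arabinose diethyl dithioacetal (primary tosylate, not isolated) | CCSC(SCC)[C@H]1OC(C)(C)O[C@@H]1[C@H](O)COS(=O)(=O)c2ccc(C)cc2 | intermediate
6 | 4,5-anhydro-2,3-O-isopropylidene-D-arabinose diethyl dithioacetal | CCSC(SCC)[C@H]1OC(C)(C)O[C@@H]1[C@H]2CO2 | intermediate
7 | 5,6,7-trideoxy-2,3-O-isopropylidene-D-arabino-heptose diethyl dithioacetal | CCSC(SCC)[C@H]1OC(C)(C)O[C@@H]1[C@H](O)CCC | intermediate
8 | 1-hydroxycyclopropane-1-carboxylic acid | OC(=O)C1(O)CC1 | starting material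
9 | tert-butyldimethylsilyl 1-[(tert-butyldimethylsilyl)oxy]cyclopropane-1-carboxylate (bis-silylated acid, not isolated) | CC(C)(C)[Si](C)(C)OC(=O)C1(O[Si](C)(C)C(C)(C)C)CC1 | intermediate
10 | 1-[(tert-butyldimethylsilyl)oxy]cyclopropane-1-carboxylic acid | OC(=O)C1(O[Si](C)(C)C(C)(C)C)CC1 | intermediate
11 | 1-[(tert-butyldimethylsilyl)oxy]cyclopropane-1-carboxylic 2,4,6-trichlorobenzoic anhydride (mixed anhydride, not isolated) | CC(C)(C)[Si](C)(C)OC1(CC1)C(=O)OC(=O)c2c(Cl)cc(Cl)cc2Cl | intermediate
12 | 4-O-{1-[(tert-butyldimethylsilyl)oxy]cyclopropane-1-carbonyl}-5,6,7-trideoxy-2,3-O-isopropylidene-D-arabino-heptose diethyl dithioacetal | CCSC(SCC)[C@H]1OC(C)(C)O[C@@H]1[C@@H](CCC)OC(=O)C2(O[Si](C)(C)C(C)(C)C)CC2 | intermediate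
13 | 4-O-{1-[(tert-butyldimethylsilyl)oxy]cyclopropane-1-carbonyl}-5,6,7-trideoxy-2,3-O-isopropylidene-aldehydo-D-arabino-heptose | O=C[C@H]1OC(C)(C)O[C@@H]1[C@@H](CCC)OC(=O)C2(O[Si](C)(C)C(C)(C)C)CC2 | intermediate
14 | iodoform | IC(I)I | starting material
15 | (1R)-1-[(4R,5R)-5-[(E)-2-iodoethenyl]-2,2-dimethyl-1,3-dioxolan-4-yl]butyl 1-[(tert-butyldimethylsilyl)oxy]cyclopropane-1-carboxylate | I/C=C/[C@H]1OC(C)(C)O[C@@H]1[C@@H](CCC)OC(=O)C2(O[Si](C)(C)C(C)(C)C)CC2 | intermediate
16 | (1R)-1-[(4R,5R)-5-[(E)-2-iodoethenyl]-2,2-dimethyl-1,3-dioxolan-4-yl]butyl 1-hydroxycyclopropane-1-carboxylate | I/C=C/[C@H]1OC(C)(C)O[C@@H]1[C@@H](CCC)OC(=O)C2(O)CC2 | intermediate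
17 | (5E,7R,8R,9R)-7,8-(isopropylidenedioxy)-2-oxododec-5-en-9-olide | CCC[C@H]1OC(=O)C(=O)CC/C=C/[C@H]2OC(C)(C)O[C@H]12 | intermediate
18 | (2R,5E,7R,8R,9R)-2-hydroxy-7,8-(isopropylidenedioxy)dodec-5-en-9-olide | CCC[C@H]1OC(=O)[C@H](O)CC/C=C/[C@H]2OC(C)(C)O[C@H]12 | intermediate
19 | (2E,4E)-muconic acid | OC(=O)/C=C/C=C/C(=O)O | starting material
20 | (2E,4E)-6-[(4-methoxybenzyl)oxy]-6-oxohexa-2,4-dienoic acid | OC(=O)/C=C/C=C/C(=O)OCc1ccc(OC)cc1 | intermediate
21 | (2R,5E,7R,8R,9R)-7,8-(isopropylidenedioxy)-2-{[(2E,4E)-6-[(4-methoxybenzyl)oxy]-6-oxohexa-2,4-dienoyl]oxy}dodec-5-en-9-olide | CCC[C@H]1OC(=O)[C@H](OC(=O)/C=C/C=C/C(=O)OCc3ccc(OC)cc3)CC/C=C/[C@H]2OC(C)(C)O[C@H]12 | intermediate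
22 | (2R,5E,7R,8S,9R)-2-{[(2E,4E)-5-carboxypenta-2,4-dienoyl]oxy}-7,8-dihydroxydodec-5-en-9-olide | CCC[C@H]1OC(=O)[C@H](OC(=O)/C=C/C=C/C(=O)O)CC/C=C/[C@@H](O)[C@@H]1O | target

## Step count and risks

Total step count: 15. Longest linear sequence: 13 steps from D-arabinose (steps 1–5, 7–12, 14, 15); steps 6 and 13 prepare the two acids.

**Step 11 (key step, new method).**
- What may go wrong: beta-hydride elimination of the C4 palladium homoenolate toward C3, which would give an acyclic vinyl ketone and a palladium hydride that reduces the C–I bond; intermolecular coupling to oligomers; carbonate-induced opening of the cyclopropanol to the 2-oxobutanoate before palladium engages; aldol-type decay of the enolisable 2-oxo lactone under base.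
- Fallback (known chemistry, sets out from alcohol 7 and returns at 18, bypassing steps 6–12):
  - Alcohol 7 is esterified under Yamaguchi conditions with (2R)-2-[(tert-butyldimethylsilyl)oxy]hex-5-enoic acid F1, a building block obtainable from hex-5-enoic acid by auxiliary-controlled alpha-hydroxylation. This gives the dithioacetal ester F2.
  - Hydrolysis of the dithioacetal (HgCl2, CaCO3, aqueous MeCN) gives the aldehyde F3.
  - Wittig methylenation (Ph3P=CH2, THF, −78 → 0 °C) gives the diene F4.
  - Ring-closing metathesis at high dilution (second-generation Grubbs catalyst, CH2Cl2, reflux) closes the ring at C5=C6 to the silyl ether F5.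
  - HF·pyridine frees 18.
  - The cost is that the alkene geometry is then made in the ring-closing event, and C2 comes from the hydroxy acid instead of from a reduction.

**Step 12.**
- What may go wrong: low facial selectivity, because the induction expected of the borane toward a ring-constrained alpha-keto lactone rests on a model, and the two flanks of the ketone differ little in size.
- Fallback (sets out from 17, returns at 21): the ketone is reduced with whichever hydride gives mainly the C2 epimer, (2S,5E,7R,8R,9R)-2-hydroxy-7,8-(isopropylidenedioxy)dodec-5-en-9-olide F6. F6 is then esterified with 20 under Mitsunobu conditions (PPh3, diisopropyl azodicarboxylate, THF, 0 °C), which inverts C2 and gives 21 directly. Any mixture of 18 and F6 can thus be separated and converged on 21.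

**Step 9.**
- What may go wrong: erosion of the E/Z ratio, epimerisation of the alpha-alkoxy aldehyde at C7 during handling, or sluggish addition next to the dioxolane.
- Fallback (sets out from 13, returns at 15): homologation with dimethyl (1-diazo-2-oxopropyl)phosphonate and K2CO3 in MeOH gives the alkyne (1R)-1-[(4R,5R)-5-ethynyl-2,2-dimethyl-1,3-dioxolan-4-yl]butyl 1-[(tert-butyldimethylsilyl)oxy]cyclopropane-1-carboxylate F7. Hydrozirconation with Cp2Zr(H)Cl followed by I2 gives the E iodide 15 by syn addition.

**Step 10.**
- What may go wrong: opening of the liberated cyclopropanol to the 2-oxobutanoate, or acyl transfer, if fluoride generates the free alkoxide.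
- Fallback (sets out from 15, returns at 17, no new compound): the silyl ether is taken straight into the conditions of step 11 with anhydrous CsF as base and fluoride source. The cyclopropanolate is then released slowly in the presence of the alkenylpalladium species and never accumulates.

**Step 15.**
- What may go wrong: benzylation of the diol by the 4-methoxybenzyl cation, trifluoroacetylation, ionisation at the allylic C7 oxygen, or ring contraction by transesterification onto the freed hydroxyls in strong acid.
- Fallback (sets out from 18, returns at 22):
  - Alcohol 18 is acylated (EDC·HCl, DMAP) with (2E,4E)-6-(allyloxy)-6-oxohexa-2,4-dienoic acid F8, made from 19 and allyl bromide as in step 13. This gives the allyl ester acetonide F9.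
  - The acetonide is removed with aqueous AcOH at 40 °C to give the diol allyl ester F10.
  - The allyl group is transferred to N-methylaniline with Pd(PPh3)4 in THF under neutral conditions to give 22.

## Further compounds

F1 | step 11 | (2R)-2-[(tert-butyldimethylsilyl)oxy]hex-5-enoic acid | C=CCC[C@@H](O[Si](C)(C)C(C)(C)C)C(=O)O
F2 | step 11 | 4-O-[(2R)-2-[(tert-butyldimethylsilyl)oxy]hex-5-enoyl]-5,6,7-trideoxy-2,3-O-isopropylidene-D-arabino-heptose diethyl dithioacetal | CCSC(SCC)[C@H]1OC(C)(C)O[C@@H]1[C@@H](CCC)OC(=O)[C@H](O[Si](C)(C)C(C)(C)C)CCC=C
F3 | step 11 | 4-O-[(2R)-2-[(tert-butyldimethylsilyl)oxy]hex-5-enoyl]-5,6,7-trideoxy-2,3-O-isopropylidene-aldehydo-D-arabino-heptose | O=C[C@H]1OC(C)(C)O[C@@H]1[C@@H](CCC)OC(=O)[C@H](O[Si](C)(C)C(C)(C)C)CCC=C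
F4 | step 11 | (1R)-1-[(4R,5R)-5-ethenyl-2,2-dimethyl-1,3-dioxolan-4-yl]butyl (2R)-2-[(tert-butyldimethylsilyl)oxy]hex-5-enoate | C=C[C@H]1OC(C)(C)O[C@@H]1[C@@H](CCC)OC(=O)[C@H](O[Si](C)(C)C(C)(C)C)CCC=C
F5 | step 11 | (2R,5E,7R,8R,9R)-2-[(tert-butyldimethylsilyl)oxy]-7,8-(isopropylidenedioxy)dodec-5-en-9-olide | CCC[C@H]1OC(=O)[C@H](O[Si](C)(C)C(C)(C)C)CC/C=C/[C@H]2OC(C)(C)O[C@H]12
F6 | step 12 | (2S,5E,7R,8R,9R)-2-hydroxy-7,8-(isopropylidenedioxy)dodec-5-en-9-olide | CCC[C@H]1OC(=O)[C@@H](O)CC/C=C/[C@H]2OC(C)(C)O[C@H]12
F7 | step 9 | (1R)-1-[(4R,5R)-5-ethynyl-2,2-dimethyl-1,3-dioxolan-4-yl]butyl 1-[(tert-butyldimethylsilyl)oxy]cyclopropane-1-carboxylate | C#C[C@H]1OC(C)(C)O[C@@H]1[C@@H](CCC)OC(=O)C2(O[Si](C)(C)C(C)(C)C)CC2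
F0 | step 10 | none | none
F8 | step 15 | (2E,4E)-6-(allyloxy)-6-oxohexa-2,4-dienoic acid | OC(=O)/C=C/C=C/C(=O)OCC=C
F9 | step 15 | (2R,5E,7R,8R,9R)-2-{[(2E,4E)-6-(allyloxy)-6-oxohexa-2,4-dienoyl]oxy}-7,8-(isopropylidenedioxy)dodec-5-en-9-olide | CCC[C@H]1OC(=O)[C@H](OC(=O)/C=C/C=C/C(=O)OCC=C)CC/C=C/[C@H]2OC(C)(C)O[C@H]12
F10 | step 15 | (2R,5E,7R,8S,9R)-2-{[(2E,4E)-6-(allyloxy)-6-oxohexa-2,4-dienoyl]oxy}-7,8-dihydroxydodec-5-en-9-olide | CCC[C@H]1OC(=O)[C@H](OC(=O)/C=C/C=C/C(=O)OCC=C)CC/C=C/[C@@H](O)[C@@H]1O
A1 | alternative 1 | Passerini adduct: open-chain C1–C12 anilide of 2-(2,2-dimethoxyethyl)aniline with the 2R mono-allyl muconate ester, E-C5=C6, 7,8-acetonide and 9-O-triethylsilyl ether, C7–C9 configured as in 22 | CCC[C@@H](O[Si](CC)(CC)CC)[C@H]1OC(C)(C)O[C@@H]1/C=C/CC[C@@H](OC(=O)/C=C/C=C/C(=O)OCC=C)C(=O)Nc2ccccc2CC(OC)OC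
A2 | alternative 1 | C2–C12 aldehyde (C2 as formyl carbon) with E-C5=C6, 7,8-acetonide and 9-O-triethylsilyl ether, C7–C9 configured as in 22 | CCC[C@@H](O[Si](CC)(CC)CC)[C@H]1OC(C)(C)O[C@@H]1/C=C/CCC=O
A3 | alternative 2 | 7,8-acetonide of the target, (2R,5E,7R,8R,9R)-2-{[(2E,4E)-5-carboxypenta-2,4-dienoyl]oxy}-7,8-(isopropylidenedioxy)dodec-5-en-9-olide | CCC[C@H]1OC(=O)[C@H](OC(=O)/C=C/C=C/C(=O)O)CC/C=C/[C@H]2OC(C)(C)O[C@H]12
A4 | alternative 2 | C2 ester of 18 with cis-cyclobut-3-ene-1,2-dicarboxylic acid, free second carboxyl (one of the two cis diastereomers shown) | CCC[C@H]1OC(=O)[C@H](OC(=O)[C@H]3C=C[C@H]3C(=O)O)CC/C=C/[C@H]2OC(C)(C)O[C@H]12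
A5 | alternative 2 | cis-cyclobut-3-ene-1,2-dicarboxylic anhydride (meso) | O=C1OC(=O)[C@H]2C=C[C@@H]12
A6 | alternative 3 | ten-membered E-lactone with 2-O- and 7-O-tert-butyldimethylsilyl ethers and 8-O-(4-methoxybenzyl) ether, configured as in 22 | CCC[C@H]1OC(=O)[C@H](O[Si](C)(C)C(C)(C)C)CC/C=C/[C@@H](O[Si](C)(C)C(C)(C)C)[C@@H]1OCc2ccc(OC)cc2
A7 | alternative 3 | fused cyclohexane–tetrahydropyran hemiketal (C1–C6 bond intact) with tributylstannyl on C5, protecting groups as in A6; C2, C7, C8, C9 as in 22, C1, C5, C6 left open | CCC[C@H]1OC2(O)[C@H](O[Si](C)(C)C(C)(C)C)CCC([Sn](CCCC)(CCCC)CCCC)C2[C@@H](O[Si](C)(C)C(C)(C)C)[C@@H]1OCc3ccc(OC)cc3
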